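**Plan**

1. Retrosynthesis: the two malonate C–O bonds are cut first (the target is a C2-symmetric diester of (13E)-labd-13-ene-8α,15-diol). Then come C13=C14, C8–C17 with the C8–O bond, C9–C11, C2–C3 of ring A, C10–C1 and C10–C20, and last ring B (C5–C6 and C9–C10).
2. Forward: ring B is made first as a cyclohexenone, C10 is made quaternary by two conjugate additions, and ring A is closed at C2–C3 by ring-closing metathesis. The C9 chain, the 13E enoate, the C8 carbinol and the double esterification follow.
3. Enabling feature: ring A holds both quaternary carbons, C4 (gem-dimethyl) and C10 (angular methyl), and C2–C3 is its only bond between two plain CH2 groups. A vinyl group on C4 and an allyl group on C10, trans and gauche on ring B, can therefore be joined as a C2=C3 alkene with no stereocentre at stake and with Thorpe–Ingold help from C4 and C10.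
4. Stereochemistry: C5 from an enamine-catalysed Michael addition; C10 from conjugate allylation anti to the C5 substituent; C9 by equilibration next to the C8 ketone; C8 by α-face epoxidation of the 8(17)-alkene and hydride opening; 13E from the Horner–Wadsworth–Emmons step.
5. Labdane numbering is used for all compounds (ring A: C1–C5, C10; ring B: C5–C10; chain C11–C16; C17 on C8; C18 and C19 on C4; C20 on C10).

Key step: step 5

Assumption: the (S)-diarylprolinol ether is taken to give the 2S aldehyde 3 by the usual enamine model (electrophile anti to the diarylmethyl group); with the opposite sense of induction the (R)-catalyst is used instead.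

**Step 1**
Reactants: 1 3,3-dimethylpent-4-enal; 2 methyl vinyl ketone
Product: 3 (2S)-2-(2-methylbut-3-en-2-yl)-5-oxohexanal
Conditions: (S)-2-(methoxydiphenylmethyl)pyrrolidine (5 mol %), ethyl 3,4-dihydroxybenzoate (20 mol %), neat, 4 °C
Reagents that add atoms: none
Why: Enamine-catalysed Michael addition of the aldehyde to the enone, in which the E-enamine is attacked on the face away from the diarylmethyl group; this sets the future C5, and the quaternary β-carbon of the aldehyde suppresses self-aldol reaction.

**Step 2**
Reactants: 3 (2S)-2-(2-methylbut-3-en-2-yl)-5-oxohexanal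
Product: 4 (4R)-4-(2-methylbut-3-en-2-yl)cyclohex-2-en-1-one
Conditions: LiOH (cat.), i-PrOH, rt
Reagents that add atoms: none
Why: Intramolecular aldol condensation of the methyl ketone enolate (C9) onto the aldehyde (C10) closes ring B as the cyclohexenone; cyclisation should be faster than enolisation of the hindered aldehyde α-CH, so C5 is kept.

**Step 3**
Reactants: 4 (4R)-4-(2-methylbut-3-en-2-yl)cyclohex-2-en-1-one
Product: 6 (4R)-3-methyl-4-(2-methylbut-3-en-2-yl)cyclohex-2-en-1-one, via silyl enol ether 5 (not isolated)
Conditions: Me2CuLi, TMSCl, THF, −78 °C; then Pd(OAc)2, MeCN, rt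
Reagents that add atoms: lithium dimethylcuprate, [Li+].C[Cu-]C
Why: Cuprate 1,4-addition anti to the bulky C5 substituent with silyl trapping, followed by Saegusa–Ito oxidation (palladium enolate, β-hydride elimination of the C10–H), re-forms the enone with the C20 methyl in place; the transient C10 stereocentre is erased.

**Step 4**
Reactants: 6 (4R)-3-methyl-4-(2-methylbut-3-en-2-yl)cyclohex-2-en-1-one
Product: 7 trimethyl{[(3S,4S)-3-methyl-4-(2-methylbut-3-en-2-yl)-3-(prop-2-en-1-yl)cyclohex-1-en-1-yl]oxy}silane
Conditions: CH2=CHCH2MgBr, CuBr·SMe2, TMSCl, THF, −78 °C; non-aqueous work-up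
Reagents that add atoms: allylmagnesium bromide, C=CC[Mg]Br; chlorotrimethylsilane, C[Si](C)(C)Cl
Why: Chlorosilane-accelerated conjugate addition of allylcopper to the β,β-disubstituted enone, with axial attack anti to the pseudoaxial C5 substituent, places the allyl group trans to it (C10: CH3 β, allyl α); silylation in the flask fixes the C8–C9 enol regiochemistry.

**Step 5**
Reactants: 7 trimethyl{[(3S,4S)-3-methyl-4-(2-methylbut-3-en-2-yl)-3-(prop-2-en-1-yl)cyclohex-1-en-1-yl]oxy}silane
Product: 8 trimethyl{[(4aS,8aS)-5,5,8a-trimethyl-3,4,4a,5,8,8a-hexahydronaphthalen-2-yl]oxy}silane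
Conditions: second-generation Grubbs catalyst (5 mol %), CH2Cl2 (0.005 M), 40 °C
Reagents that add atoms: none
Why: Ring-closing olefin metathesis by the Chauvin mechanism: the ruthenium benzylidene exchanges onto the unhindered allyl terminus (C2), the new alkylidene adds across the vinyl group on C4 to a ruthenacyclobutane, and cycloreversion releases the C2=C3 double bond and, over the cycle, ethylene. The closest known reaction type is the ring-closing metathesis of 1,7-dienes to cyclohexenes in which one alkene is a vinyl group on a quaternary carbon. Ring A closes as a six-membered carbocycle, trans-fused to ring B, by intramolecular [2+2] cycloaddition and cycloreversion at C2 and C3. No stereocentre is formed; the trans ring fusion follows from the C5 and C10 configurations set in steps 1 and 4, which hold the two arms gauche and diequatorial on ring B. The step needs chemoselectivity and ring closure over oligomerisation: the only other alkene, the trisubstituted silyl enol ether C8=C9, is too hindered to enter the cycle, and the quaternary carbons C4 and C10 press the arms together (Thorpe–Ingold effect) while high dilution and loss of ethylene drive the closure.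

**Step 6**
Reactants: 8 trimethyl{[(4aS,8aS)-5,5,8a-trimethyl-3,4,4a,5,8,8a-hexahydronaphthalen-2-yl]oxy}silane; 2 methyl vinyl ketone
Product: 9 14,15,17-trinor-9-epi-labd-2-ene-8,13-dione (9β-H, chain α)
Conditions: BF3·OEt2, i-PrOH, CH2Cl2–MeNO2, −78 °C
Reagents that add atoms: none
Why: Mukaiyama–Michael addition of the regiodefined silyl enol ether to the BF3-activated enone; C9 is attacked axially on the α face, anti to the angular C20 methyl, so the 3-oxobutyl chain enters α (9-epi), which is corrected in step 8.

**Step 7**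
Reactants: 9 14,15,17-trinor-9-epi-labd-2-ene-8,13-dione
Product: 10 14,15,17-trinor-9-epi-labdane-8,13-dione
Conditions: H2 (1 atm), Pd/C, EtOAc, rt
Reagents that add atoms: none
Why: Heterogeneous hydrogenation of the cis-disubstituted C2=C3 alkene; both ketones are inert and no stereocentre is created.

**Step 8**
Reactants: 10 14,15,17-trinor-9-epi-labdane-8,13-dione
Product: 12 ethyl (13E)-8-oxo-17-norlabd-13-en-15-oate, via 9-epi keto enoate 11 (not isolated)
Conditions: (EtO)2P(O)CH2CO2Et, NaH, THF, 0 °C to rt; then NaOEt, EtOH, 40 °C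
Reagents that add atoms: triethyl phosphonoacetate, CCOC(=O)CP(=O)(OCC)OCC
Why: Horner–Wadsworth–Emmons olefination should occur only at the unhindered C13 methyl ketone (the C8 ketone is flanked by the branched C9) and favour the E enoate with the ester trans to the C12 chain, the minor Z isomer being removed by chromatography; ethoxide then equilibrates C9 through the C8–C9 enolate to the equatorial 9β chain (9α-H).

**Step 9**
Reactants: 12 ethyl (13E)-8-oxo-17-norlabd-13-en-15-oate
Product: 13 ethyl (13E)-labda-8(17),13-dien-15-oate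
Conditions: Ph3PCH3Br, KN(SiMe3)2, THF, 0 °C to 50 °C
Reagents that add atoms: methyltriphenylphosphonium bromide, C[P+](c1ccccc1)(c1ccccc1)c1ccccc1.[Br-]
Why: Wittig methylenation of the C8 ketone; the ylide should leave the β,β-disubstituted enoate alone, and C9 is already in its stable configuration.

**Step 10**
Reactants: 13 ethyl (13E)-labda-8(17),13-dien-15-oate
Product: 14 ethyl (13E)-8α,17-epoxylabd-13-en-15-oate
Conditions: mCPBA, NaHCO3, CH2Cl2, 0 °C
Reagents that add atoms: 3-chloroperbenzoic acid, OOC(=O)c1cccc(Cl)c1
Why: Prilezhaev epoxidation is chemoselective for the electron-rich 1,1-disubstituted 8(17)-alkene over the conjugated enoate and should take place on the α face, because the β face of C8 is screened by the axial C20 methyl.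

**Step 11**
Reactants: 14 ethyl (13E)-8α,17-epoxylabd-13-en-15-oate
Product: 15 (13E)-labd-13-ene-8α,15-diol
Conditions: LiAlH4, THF, 0 °C to rt
Reagents that add atoms: none
Why: Hydride opens the epoxide at the primary C17 (SN2), which leaves the 8α-oxygen as the tertiary alcohol and C17 as the 8β-methyl, and reduces the enoate 1,2 to the allylic alcohol without change of the C13=C14 geometry.

**Step 12**
Reactants: 15 (13E)-labd-13-ene-8α,15-diol (2.1 equiv); 16 malonic acid
Product: 17 bis[(13E)-8α-hydroxylabd-13-en-15-yl] malonate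
Conditions: DCC, DMAP (cat.), CH2Cl2, 0 °C to rt
Reagents that add atoms: none
Why: Steglich esterification of both carboxyl groups of malonic acid with the primary allylic alcohol; the tertiary 8α-hydroxyl is too hindered to be acylated, so no protecting group is needed.

**Compound list**

1 | 3,3-dimethylpent-4-enal | C=CC(C)(C)CC=O | starting material
2 | methyl vinyl ketone (but-3-en-2-one) | CC(=O)C=C | starting material
3 | (2S)-2-(2-methylbut-3-en-2-yl)-5-oxohexanal | O=C[C@H](C(C)(C)C=C)CCC(C)=O | intermediate
4 | (4R)-4-(2-methylbut-3-en-2-yl)cyclohex-2-en-1-one | O=C1C=C[C@H](C(C)(C)C=C)CC1 | intermediate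
5 | trimethyl{[(3S,4R)-3-methyl-4-(2-methylbut-3-en-2-yl)cyclohex-1-en-1-yl]oxy}silane | C[Si](C)(C)OC1=C[C@@H](C)[C@H](C(C)(C)C=C)CC1 | intermediate
6 | (4R)-3-methyl-4-(2-methylbut-3-en-2-yl)cyclohex-2-en-1-one | O=C1C=C(C)[C@H](C(C)(C)C=C)CC1 | intermediate
7 | trimethyl{[(3S,4S)-3-methyl-4-(2-methylbut-3-en-2-yl)-3-(prop-2-en-1-yl)cyclohex-1-en-1-yl]oxy}silane | C[Si](C)(C)OC1=C[C@@](C)(CC=C)[C@H](C(C)(C)C=C)CC1 | intermediate
8 | trimethyl{[(4aS,8aS)-5,5,8a-trimethyl-3,4,4a,5,8,8a-hexahydronaphthalen-2-yl]oxy}silane (5α-H, 10β-CH3; C2=C3 and C8=C9) | C[Si](C)(C)OC1=C[C@@]2(C)CC=CC(C)(C)[C@@H]2CC1 | intermediate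
9 | 14,15,17-trinor-9-epi-labd-2-ene-8,13-dione (9β-H) | CC(=O)CC[C@H]1[C@@]2(C)CC=CC(C)(C)[C@@H]2CCC1=O | intermediate
10 | 14,15,17-trinor-9-epi-labdane-8,13-dione (9β-H) | CC(=O)CC[C@H]1[C@@]2(C)CCCC(C)(C)[C@@H]2CCC1=O | intermediate
11 | ethyl (13E)-8-oxo-17-nor-9-epi-labd-13-en-15-oate (9β-H) | CCOC(=O)/C=C(\C)CC[C@H]1[C@@]2(C)CCCC(C)(C)[C@@H]2CCC1=O | intermediate
12 | ethyl (13E)-8-oxo-17-norlabd-13-en-15-oate (9α-H) | CCOC(=O)/C=C(\C)CC[C@@H]1[C@@]2(C)CCCC(C)(C)[C@@H]2CCC1=O | intermediate
13 | ethyl (13E)-labda-8(17),13-dien-15-oate (5α-H, 9α-H, 10β-CH3) | CCOC(=O)/C=C(\C)CC[C@@H]1[C@@]2(C)CCCC(C)(C)[C@@H]2CCC1=C | intermediate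
14 | ethyl (13E)-8α,17-epoxylabd-13-en-15-oate | CCOC(=O)/C=C(\C)CC[C@@H]1[C@@]2(C)CCCC(C)(C)[C@@H]2CC[C@]13CO3 | intermediate
15 | (13E)-labd-13-ene-8α,15-diol | OC/C=C(\C)CC[C@@H]1[C@@]2(C)CCCC(C)(C)[C@@H]2CC[C@@]1(C)O | intermediate
16 | malonic acid | OC(=O)CC(=O)O | starting material
17 | bis[(13E)-8α-hydroxylabd-13-en-15-yl] malonate | C/C(=C\COC(=O)CC(=O)OC/C=C(\C)CC[C@@H]1[C@@]2(C)CCCC(C)(C)[C@@H]2CC[C@@]1(C)O)CC[C@@H]1[C@@]2(C)CCCC(C)(C)[C@@H]2CC[C@@]1(C)O | target

**Count and risks**

Total step count: 12. Longest linear sequence: 12 steps (1 to 17).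

Step 4 (conjugate allylation). What may go wrong: the β-carbon C10 is flanked by the tert-alkyl-bearing C5, so 1,4-transfer may be slow and 1,2-addition or γ-deprotonation of the enone may take over. Fallback: from 6, CH2=CHCH2MgBr with CeCl3 in THF at −78 °C adds 1,2 to the carbonyl. The epimer with the allyl group trans to the C5 substituent, (1R,4R)-3-methyl-4-(2-methylbut-3-en-2-yl)-1-(prop-2-en-1-yl)cyclohex-2-en-1-ol F1, is separated and treated with KH and 18-crown-6 in THF. The anionic oxy-Cope rearrangement should transfer the allyl group suprafacially from C8 to C10 on the α face and give the C8–C9 potassium enolate, which is silylated in the same flask with TMSCl to come back to the route at 7.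

Step 6 (Mukaiyama–Michael addition). What may go wrong: protodesilylation of the hindered enol ether or oligomerisation of the enone may outrun bond formation at C9, which lies next to the quaternary C10. Fallback: from 8, MeLi in THF releases the lithium enolate with the same regiochemistry. SN2 alkylation with (E)-1-bromobut-2-ene on the α face gives (1S,4aS,8aS)-1-[(2E)-but-2-en-1-yl]-5,5,8a-trimethyl-3,4,4a,5,8,8a-hexahydronaphthalen-2(1H)-one F2. A Wacker–Tsuji oxidation (PdCl2, CuCl, O2, DMF–H2O), directed by the C8 carbonyl to the δ-carbon C13 of the γ,δ-unsaturated ketone, should then give the 1,5-diketone and come back to the route at 9.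

Step 8 (olefination and C9 equilibration). What may go wrong: under base the 1,5-diketone may close by intramolecular aldol addition faster than the phosphonate adds, and equilibration at the hindered C9 may be slow. Fallback: from 10, only the unhindered methyl ketone is converted to its dioxolane (1,2-bis(trimethylsilyloxy)ethane, TMSOTf cat., CH2Cl2, −78 °C) to give 13,13-ethylenedioxy-14,15,17-trinor-9-epi-labdan-8-one F3. NaOMe in MeOH, now without an aldol partner, equilibrates C9 to 13,13-ethylenedioxy-14,15,17-trinorlabdan-8-one F4. Wittig methylenation gives 13,13-ethylenedioxy-14,15-dinorlabd-8(17)-ene F5. PPTS in wet acetone releases 14,15-dinorlabd-8(17)-en-13-one F6, and Horner–Wadsworth–Emmons olefination of this single ketone comes back to the route at 13.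

**Further compounds**

F1 | step 4 | (1R,4R)-3-methyl-4-(2-methylbut-3-en-2-yl)-1-(prop-2-en-1-yl)cyclohex-2-en-1-ol | C=CC[C@@]1(O)C=C(C)[C@H](C(C)(C)C=C)CC1
F2 | step 6 | (1S,4aS,8aS)-1-[(2E)-but-2-en-1-yl]-5,5,8a-trimethyl-3,4,4a,5,8,8a-hexahydronaphthalen-2(1H)-one | C/C=C/C[C@H]1[C@@]2(C)CC=CC(C)(C)[C@@H]2CCC1=O
F3 | step 8 | 13,13-ethylenedioxy-14,15,17-trinor-9-epi-labdan-8-one | CC1(CC[C@H]2[C@@]3(C)CCCC(C)(C)[C@@H]3CCC2=O)OCCO1
F4 | step 8 | 13,13-ethylenedioxy-14,15,17-trinorlabdan-8-one | CC1(CC[C@@H]2[C@@]3(C)CCCC(C)(C)[C@@H]3CCC2=O)OCCO1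
F5 | step 8 | 13,13-ethylenedioxy-14,15-dinorlabd-8(17)-ene | CC1(CC[C@@H]2[C@@]3(C)CCCC(C)(C)[C@@H]3CCC2=C)OCCO1
F6 | step 8 | 14,15-dinorlabd-8(17)-en-13-one | CC(=O)CC[C@@H]1[C@@]2(C)CCCC(C)(C)[C@@H]2CCC1=C
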